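**Assumptions.** The C6–D3 biaryl axis (ortho groups OH, OH, OMe, H) is taken to rotate freely at room temperature, so the target is treated as achiral, as its SMILES shows. Compounds 1 and 8 and all reagents on the reagent lines are taken as commercial.

## Analysis of the target

The target 18 is a flavone. Ring A (C4a, C5, C6, C7, C8, C8a) is fused through C4a–C8a to the 4-pyranone ring C (O1, C2, C3, C4), ring B (4-hydroxyphenyl) sits on C2, and ring D, a methyl 4-methoxybenzoate, is bonded through its carbon D3 (ortho to the methoxy carbon D4, meta to the ester carbon D1) to C6. Ring A is a fully differentiated phloroglucinol: a free, chelated OH on C5, a free OH on C7, the ring oxygen O1 on C8a, ring D on C6 between the two hydroxyls, hydrogen on C8 and the acyl carbon C4 on C4a. There is no stereocentre, and the tri-ortho-substituted C6–D3 axis needs no control. The sensitive groups are three phenols of different acidity, a methyl ester, a pyranone that opens with hydroxide, and one aryl methyl ether that must survive while three other oxygens are unmasked, so methyl ethers cannot protect rings A and B. The hard part is regiochemistry: C6 and C8 are both flanked by two oxygens and differ only through the chelated 5-OH, and 6- and 8-aryl isomers can interconvert through the ring-opened diketone (Wessely–Moser rearrangement). The feature the route uses is the atom sequence C5(OH)–C6(aryl)–C7(O)–C8(H) attached to the C8a=C4a bond of ring C. This is the pattern in which a vinylketene and a siloxyalkyne combine to a 3-siloxyphenol: ketene carbonyl carbon becomes C5–OH, the aryl-bearing alkyne carbon C6, the oxygen-bearing alkyne carbon C7, the ketene α-carbon C8, and the ketene's vinyl bond becomes C8a=C4a, which can be the C2=C3 bond of a preformed 6-aryl-4-pyranone carrying rings C and B.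

## Retrosynthetic reasoning

**18 ⇒ 17.** The two Si–O bonds at O7 and O4' are cut. The O7 silyl group is delivered by the alkyne partner of the key step; the O4' group is chosen to be the same, so that one fluoride treatment frees both phenols without touching the D4 methyl ether or the ester.

**17 ⇒ 7 + 12 (key disconnection).** Ring A is taken apart at C4a–C5, C5–C6, C7–C8 and C8–C8a. This gives diazo ketone 7, a monocyclic pyranone that already holds rings C and B, and siloxyalkyne 12, which holds ring D.
- Ring D is placed on C6 by connectivity, not by a directing effect on a finished ring A.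
- O5 emerges free and O7 silylated, so the oxygens are differentiated without protecting-group steps.
- The hindered biaryl bond is never made by coupling at a tri-ortho-substituted carbon; it exists beforehand as the unhindered aryl–alkynyl bond of 12.
- The forward reaction must generate a pyranonyl ketene from 7, add it to 12 in the orientation that joins the ketene carbonyl carbon to the aryl-bearing alkyne carbon, and close the six-membered ring onto pyranone C3.

**12 ⇒ 9 ⇒ 8.** The C(sp)–O bond of 12 is cut back to terminal alkyne 9 (forward: oxygen transfer to the acetylide, then O-silylation). The D3–C(sp) bond of 9 is cut back to aryl iodide 8 (forward: cross-coupling with an ethynyl-metal donor). The ester and methyl ether are bought in place.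

**7 ⇒ 5.** The bond between the acyl carbon and the diazo carbon is cut (forward: acylation of a one-carbon diazo donor by acid chloride 6).

**5 ⇒ 3.** Ring C is cut at the ring O–C bond and at the C2–C3 bond next to the carboxyl group, leading to triketo ester 4 and then to diketone 3 plus an oxalic diester. The terminal methyl carbon of 3 becomes pyranone C3, and acid closes and dehydrates the tricarbonyl chain.

**3 ⇒ 2 ⇒ 1.** The C–C bond to the acetyl group is cut (forward: C-acetylation of the methyl ketone), then the Si–O bond, back to commercial 1.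

## Alternatives that were turned down

**Alternative 1: Suzuki–Miyaura coupling at C6–D3 (the textbook route).**
- Disconnection: the biaryl bond.
- Forward: apigenin A1 is benzylated to its 7,4'-dibenzyl ether A2, iodinated ortho to the chelated 5-OH to the 6-iodide A3, coupled with [2-methoxy-5-(methoxycarbonyl)phenyl]boronic acid A4 to the dibenzyl ether A5, and debenzylated.
- Why turned down: it is short, and it is kept below as the fallback. Its regiochemistry rests on an empirical C6-over-C8 preference in the halogenation of A2, not on connectivity. The coupling joins a tri-ortho-substituted carbon next to a free phenol, where protodeiodination competes with transmetalation. It is also the route most chemists would draw first, which the brief excludes as the main line.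

**Alternative 2: ring D from a 2-pyrone.**
- Disconnection: ring D at D1–D2 and D3–D4... more exactly, the four ring-D carbons D1, D2, D5, D6 come from methyl coumalate A7 and D3, D4 from a ketene acetal.
- Forward: inverse-electron-demand Diels–Alder reaction of A7 with the flavon-6-yl ketene dimethyl acetal A6, then loss of CO2 and methanol. Polarity puts the ester para to OMe and the flavonyl group ortho to OMe, giving A5.
- Why turned down: the pattern is right, but A6 can only be reached from a flavone already functionalised at C6, in practice from A3, by a two-carbon coupling and acetal formation. It therefore inherits the regiochemical problem of alternative 1 and adds at least three steps. A ketene acetal next to the acidic 5-OH would protonate and hydrolyse, and its nucleophilic carbon, flanked by two ortho oxygens, is hindered for bonding to pyrone C6.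

**Alternative 3: direct C6–H arylation.**
- Disconnection: the biaryl bond, with C6 not prefunctionalised.
- Forward: Pinhey arylation of A2 with the aryllead triacetate A8 (ligand coupling on a tetravalent lead aryloxide, pyridine, CHCl3).
- Why turned down: the only free phenol of A2 is the chelated 5-OH, a poor ligand for lead. If O7 is left free instead, lead binds there and C6 and C8 are both ortho, so arylation at C8 competes. A8 costs two steps and stoichiometric lead. A dehydrogenative variant fails on electronics: ring D is the less oxidisable and less nucleophilic partner, so oxidation would dimerise the flavone instead.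

Key step: step 7

## Route

**Step 1**
Reactants: 1 1-(4-hydroxyphenyl)ethan-1-one
Product: 2 1-{4-[(triisopropylsilyl)oxy]phenyl}ethan-1-one
Conditions: i-Pr3SiCl, imidazole, DMF, 25 °C
Reagents that add atoms: triisopropylsilyl chloride CC(C)[Si](Cl)(C(C)C)C(C)C
Why: Standard imidazole-promoted silylation of a phenol; the aryl triisopropylsilyl ether should tolerate the amide bases, trifluoroacetic acid and acid chloride chemistry that follow, and it falls together with the O7 silyl group at the end.

**Step 2**
Reactants: 2 1-{4-[(triisopropylsilyl)oxy]phenyl}ethan-1-one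
Product: 3 1-{4-[(triisopropylsilyl)oxy]phenyl}butane-1,3-dione
Conditions: MgBr2·OEt2, i-Pr2NEt, 1-acetylbenzotriazole, CH2Cl2, 25 °C
Reagents that add atoms: 1-acetyl-1H-benzotriazole CC(=O)n1nnc2ccccc21
Why: Soft-enolisation C-acylation (Claisen-type) of a methyl ketone; the magnesium-chelated diketonate product should not be acylated again, and no alkoxide is released that could attack the aryl silyl ether.

**Step 3**
Reactants: 3 1-{4-[(triisopropylsilyl)oxy]phenyl}butane-1,3-dione
Product: 5 4-oxo-6-{4-[(triisopropylsilyl)oxy]phenyl}-4H-pyran-2-carboxylic acid, via triketo ester 4 (not isolated)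
Conditions: LiN(i-Pr)2 (3.1 equiv), THF, −78 → 0 °C; (t-BuO2C)2, −78 °C; aq. HCl quench; then CF3CO2H/CH2Cl2 (1:1), 25 → 40 °C
Reagents that add atoms: di-tert-butyl oxalate CC(C)(C)OC(=O)C(=O)OC(C)(C)C
Why: Crossed Claisen acylation of the 1,3-diketone dianion at its terminal, more basic carbon, then acid-catalysed cyclodehydration of the 1,3,5-tricarbonyl chain to the 4-pyranone with acidolysis of the tert-butyl ester in the same pot; the aryl silyl ether is stable to both stages.

**Step 4**
Reactants: 5 4-oxo-6-{4-[(triisopropylsilyl)oxy]phenyl}-4H-pyran-2-carboxylic acid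
Product: 7 2-(2-diazoacetyl)-6-{4-[(triisopropylsilyl)oxy]phenyl}-4H-pyran-4-one, via acid chloride 6 (not isolated)
Conditions: (COCl)2, cat. DMF, CH2Cl2, 0 → 25 °C; evaporate; then CH2N2 (3 equiv), Et2O, −10 → 0 °C, short contact time, AcOH quench
Reagents that add atoms: diazomethane C=[N+]=[N-]; oxalyl chloride O=C(Cl)C(=O)Cl (chlorine of 6 only)
Why: Acylation of diazomethane by an acid chloride (first stage of the Arndt–Eistert sequence), with excess diazomethane taking up HCl; acylation at low temperature should be much faster than dipolar cycloaddition to the oxygen-substituted pyranone double bond.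

**Step 5**
Reactants: 8 methyl 3-iodo-4-methoxybenzoate
Product: 9 methyl 3-ethynyl-4-methoxybenzoate
Conditions: HC≡CMgBr, ZnBr2, THF, 0 °C; then 8, Pd(PPh3)4 (5 mol %), THF, 25 °C
Reagents that add atoms: ethynylmagnesium bromide C#C[Mg]Br (transmetalated to ethynylzinc bromide)
Why: Negishi coupling of an aryl iodide with ethynylzinc bromide should give the terminal arylalkyne directly as the mono-coupled product; the zinc reagent tolerates the methyl ester.

**Step 6**
Reactants: 9 methyl 3-ethynyl-4-methoxybenzoate
Product: 12 methyl 4-methoxy-3-{[(triisopropylsilyl)oxy]ethynyl}benzoate, via lithium acetylide 10 (not isolated), via lithium ynolate 11 (not isolated)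
Conditions: LiN(SiMe3)2, THF, −78 °C; t-BuOOLi (from t-BuOOH and LiN(SiMe3)2), −78 → 0 °C; i-Pr3SiOTf, −78 → 0 °C; chromatography on Et3N-deactivated silica
Reagents that add atoms: tert-butyl hydroperoxide CC(C)(C)OO (one oxygen atom, used as its lithium salt); triisopropylsilyl trifluoromethanesulfonate CC(C)[Si](OS(=O)(=O)C(F)(F)F)(C(C)C)C(C)C; lithium bis(trimethylsilyl)amide [Li+].C[Si](C)(C)[N-][Si](C)(C)C (lithium of 10 and 11 only)
Why: Oxidation of a lithium acetylide by lithium tert-butyl peroxide (electrophilic oxygen transfer) gives the lithium ynolate, which the bulky silyl triflate traps on oxygen; the non-nucleophilic amide base and low temperature should spare the electron-rich methyl ester.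

**Step 7**
Reactants: 7 2-(2-diazoacetyl)-6-{4-[(triisopropylsilyl)oxy]phenyl}-4H-pyran-4-one (1.3 equiv); 12 methyl 4-methoxy-3-{[(triisopropylsilyl)oxy]ethynyl}benzoate
Product: 17 methyl 3-[5-hydroxy-4-oxo-7-[(triisopropylsilyl)oxy]-2-{4-[(triisopropylsilyl)oxy]phenyl}-4H-chromen-6-yl]-4-methoxybenzoate, via pyranonyl ketene 13 (not isolated), via cyclobutenone 14 (not isolated), via dienylketene 15 (not isolated), via cyclohexadienone 16 (not isolated)
Conditions: hν (450 nm LED, or Hg lamp through Pyrex), ClCH2CH2Cl (0.2 M), 25 °C; then 80 °C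
Reagents that add atoms: none
Why: This is a Danheiser benzannulation in its second-generation form: light triggers the Wolff rearrangement of 7, the pyranon-2-yl group shifts to the diazo carbon, and ketene 13 results. Ketene 13 and siloxyalkyne 12 undergo a [2+2] cycloaddition in which the nucleophilic, aryl-bearing alkyne carbon attacks the ketene carbonyl carbon, giving cyclobutenone 14. On heating, 14 opens in a reversible 4π-electrocyclic step to dienylketene 15, which closes by a thermal 6π-electrocyclisation between the ketene carbon and pyranone C3 to 16, and 16 tautomerises to the phenol 17. The closest known reaction type is the benzannulation of vinyl, aryl and heteroaryl diazomethyl ketones with siloxyalkynes to fused 3-siloxyphenols. Ring A is the only ring closed (six-membered carbocycle, electrocyclic closure then enolisation); the sp3 centres of 14 and 16 are transient and no stereocentre remains. The orientation of the [2+2] step, which puts ring D on C6 between O5 and O7, is secured by the polarisation of the siloxyalkyne against the electrophilic central ketene carbon. The ring fusion is unambiguous because the only carbon neighbour of the ketene-bearing pyranone carbon is C3; the geometry of 15 that cannot cyclise reverts to 14 and is funnelled through the productive isomer. Light at 450 nm should be absorbed by the diazo ketone alone, which spares the pyranone chromophore, and O5 emerges free and chelated while O7 emerges silylated.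

**Step 8**
Reactants: 17 methyl 3-[5-hydroxy-4-oxo-7-[(triisopropylsilyl)oxy]-2-{4-[(triisopropylsilyl)oxy]phenyl}-4H-chromen-6-yl]-4-methoxybenzoate
Product: 18 methyl 3-[5,7-dihydroxy-2-(4-hydroxyphenyl)-4-oxo-4H-chromen-6-yl]-4-methoxybenzoate
Conditions: Bu4NF (2.5 equiv), AcOH (2.5 equiv), THF, 0 → 25 °C
Reagents that add atoms: none
Why: Fluoride cleavage of both aryl silyl ethers; acetic acid buffering should keep the phenoxides from attacking the ester or the pyranone, and the methyl ether and methyl ester are inert to fluoride.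

## Compound list

1 | 1-(4-hydroxyphenyl)ethan-1-one | CC(=O)c1ccc(O)cc1 | starting material
2 | 1-{4-[(triisopropylsilyl)oxy]phenyl}ethan-1-one | CC(=O)c1ccc(O[Si](C(C)C)(C(C)C)C(C)C)cc1 | intermediate
3 | 1-{4-[(triisopropylsilyl)oxy]phenyl}butane-1,3-dione | CC(=O)CC(=O)c1ccc(O[Si](C(C)C)(C(C)C)C(C)C)cc1 | intermediate
4 | tert-butyl 2,4,6-trioxo-6-{4-[(triisopropylsilyl)oxy]phenyl}hexanoate | CC(C)(C)OC(=O)C(=O)CC(=O)CC(=O)c1ccc(O[Si](C(C)C)(C(C)C)C(C)C)cc1 | intermediate
5 | 4-oxo-6-{4-[(triisopropylsilyl)oxy]phenyl}-4H-pyran-2-carboxylic acid | OC(=O)c1cc(=O)cc(-c2ccc(O[Si](C(C)C)(C(C)C)C(C)C)cc2)o1 | intermediate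
6 | 4-oxo-6-{4-[(triisopropylsilyl)oxy]phenyl}-4H-pyran-2-carbonyl chloride | O=C(Cl)c1cc(=O)cc(-c2ccc(O[Si](C(C)C)(C(C)C)C(C)C)cc2)o1 | intermediate
7 | 2-(2-diazoacetyl)-6-{4-[(triisopropylsilyl)oxy]phenyl}-4H-pyran-4-one | [N-]=[N+]=CC(=O)c1cc(=O)cc(-c2ccc(O[Si](C(C)C)(C(C)C)C(C)C)cc2)o1 | intermediate
8 | methyl 3-iodo-4-methoxybenzoate | COC(=O)c1ccc(OC)c(I)c1 | starting material
9 | methyl 3-ethynyl-4-methoxybenzoate | COC(=O)c1ccc(OC)c(C#C)c1 | intermediate
10 | lithium [2-methoxy-5-(methoxycarbonyl)phenyl]acetylide | COC(=O)c1ccc(OC)c(C#[C-])c1.[Li+] | intermediate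
11 | lithium 2-[2-methoxy-5-(methoxycarbonyl)phenyl]ethyn-1-olate | COC(=O)c1ccc(OC)c(C#C[O-])c1.[Li+] | intermediate
12 | methyl 4-methoxy-3-{[(triisopropylsilyl)oxy]ethynyl}benzoate | COC(=O)c1ccc(OC)c(C#CO[Si](C(C)C)(C(C)C)C(C)C)c1 | intermediate
13 | 2-(2-oxoethenyl)-6-{4-[(triisopropylsilyl)oxy]phenyl}-4H-pyran-4-one (pyranonyl ketene) | O=C=Cc1cc(=O)cc(-c2ccc(O[Si](C(C)C)(C(C)C)C(C)C)cc2)o1 | intermediate
14 | methyl 4-methoxy-3-[4-oxo-3-(4-oxo-6-{4-[(triisopropylsilyl)oxy]phenyl}-4H-pyran-2-yl)-2-[(triisopropylsilyl)oxy]cyclobut-1-en-1-yl]benzoate (racemic) | O=C1C(c2cc(=O)cc(-c3ccc(O[Si](C(C)C)(C(C)C)C(C)C)cc3)o2)C(O[Si](C(C)C)(C(C)C)C(C)C)=C1c1cc(C(=O)OC)ccc1OC | intermediate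
15 | methyl 4-methoxy-3-[1-oxo-4-(4-oxo-6-{4-[(triisopropylsilyl)oxy]phenyl}-4H-pyran-2-yl)-3-[(triisopropylsilyl)oxy]buta-1,3-dien-2-yl]benzoate (ketene carbon and pyranonyl group cis) | O=C=C(c1cc(C(=O)OC)ccc1OC)/C(O[Si](C(C)C)(C(C)C)C(C)C)=C\c1cc(=O)cc(-c2ccc(O[Si](C(C)C)(C(C)C)C(C)C)cc2)o1 | intermediate
16 | methyl 3-[4,5-dioxo-7-[(triisopropylsilyl)oxy]-2-{4-[(triisopropylsilyl)oxy]phenyl}-4a,5-dihydro-4H-chromen-6-yl]-4-methoxybenzoate (racemic keto tautomer) | O=C1C(c2cc(C(=O)OC)ccc2OC)=C(O[Si](C(C)C)(C(C)C)C(C)C)C=C2OC(c3ccc(O[Si](C(C)C)(C(C)C)C(C)C)cc3)=CC(=O)C12 | intermediate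
17 | methyl 3-[5-hydroxy-4-oxo-7-[(triisopropylsilyl)oxy]-2-{4-[(triisopropylsilyl)oxy]phenyl}-4H-chromen-6-yl]-4-methoxybenzoate | COC(=O)c1ccc(OC)c(-c2c(O[Si](C(C)C)(C(C)C)C(C)C)cc3oc(-c4ccc(O[Si](C(C)C)(C(C)C)C(C)C)cc4)cc(=O)c3c2O)c1 | intermediate
18 | methyl 3-[5,7-dihydroxy-2-(4-hydroxyphenyl)-4-oxo-4H-chromen-6-yl]-4-methoxybenzoate | COC(=O)c1ccc(OC)c(-c2c(O)cc3oc(-c4ccc(O)cc4)cc(=O)c3c2O)c1 | target

## Step count and risk

Total: 8 steps. Longest linear sequence: 6 steps (1, 2, 3, 4, 7, 8); the alkyne branch (steps 5, 6) joins at step 7.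

**Step 7 (key step).** The most likely failure is slow capture of ketene 13 by the hindered, aryl-substituted siloxyalkyne, so that the ketene dimerises or reacts with unconsumed diazo ketone. A second risk is incomplete thermal ring opening of the cyclobutenone, or photodegradation of the pyranone if shorter wavelengths are needed.
Fallback (from 8, back at 18): 8 is converted by Miyaura borylation (B2pin2, Pd(dppf)Cl2, KOAc, dioxane, 80 °C) into methyl 4-methoxy-3-(4,4,5,5-tetramethyl-1,3,2-dioxaborolan-2-yl)benzoate F1. Commercial apigenin F2 is benzylated at O7 and O4' (BnBr, K2CO3, DMF; the chelated 5-OH stays free) to 7-(benzyloxy)-2-[4-(benzyloxy)phenyl]-5-hydroxy-4H-chromen-4-one F3. This is iodinated ortho to the free 5-OH (BnMe3N·ICl2, CaCO3, CH2Cl2/MeOH) to the 6-iodide F4. F4 and F1 are joined by Suzuki–Miyaura coupling (Pd(OAc)2, SPhos, K3PO4, toluene/H2O, 80 °C) to the dibenzyl ether F5, and hydrogenolysis (H2, Pd/C, EtOAc/MeOH) gives 18.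

**Step 6.** The most likely failure is nucleophilic attack of the lithium peroxide or of the ynolate on the methyl ester before silylation, or protonation and hydrolysis of the siloxyalkyne during purification.
Fallback (from 9, back at 18): the ester is carried as a carboxylate, which is inert to both nucleophiles. Saponification of 9 (LiOH, THF/H2O) gives 3-ethynyl-4-methoxybenzoic acid F6. Double deprotonation (LiN(SiMe3)2, 2 equiv), oxidation with t-BuOOLi and double silylation (i-Pr3SiOTf) give triisopropylsilyl 4-methoxy-3-{[(triisopropylsilyl)oxy]ethynyl}benzoate F7. Benzannulation with 7 under the conditions of step 7 gives the tris-silyl flavone F8, Bu4NF/AcOH frees the carboxylic acid F9, and Fischer esterification (MeOH, cat. H2SO4, 65 °C), which leaves phenols unmethylated, gives 18.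

**Step 4.** The most likely failure is 1,3-dipolar cycloaddition of diazomethane to the acyl-activated C2=C3 bond of the pyranone, or conversion of the pyranone carbonyl into a 4-chloropyrylium salt during acid chloride formation.
Fallback (from 3, back at 7): the diazo group is installed by diazo transfer instead of acylation. The dianion of 3 (LiN(i-Pr)2) is acylated with methyl 2,2-dimethoxypropanoate to 6,6-dimethoxy-1-{4-[(triisopropylsilyl)oxy]phenyl}heptane-1,3,5-trione F10. Wet CF3CO2H cyclises it and unmasks the ketone to give 2-acetyl-6-{4-[(triisopropylsilyl)oxy]phenyl}-4H-pyran-4-one F11. Its lithium enolate (LiN(SiMe3)2, −78 °C) is trifluoroacetylated with CF3CO2CH2CF3 to the trifluoroacetyl diketone F12, and MsN3, Et3N, H2O in MeCN effect diazo transfer with loss of trifluoroacetate to give 7.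

**Step 3.** The most likely failure is a second addition of the dianion to the reactive α-keto ester carbonyl of 4, or incomplete cyclodehydration with competing five-ring lactonisation onto the ester.
Fallback (from 3, back at 5): the carboxyl carbon is brought in as a methyl group and oxidised. The dianion of 3 is acetylated with N-methoxy-N-methylacetamide to 1-{4-[(triisopropylsilyl)oxy]phenyl}hexane-1,3,5-trione F13. CF3CO2H cyclodehydrates it to 2-methyl-6-{4-[(triisopropylsilyl)oxy]phenyl}-4H-pyran-4-one F14. Riley oxidation (SeO2, dioxane, 100 °C) gives 4-oxo-6-{4-[(triisopropylsilyl)oxy]phenyl}-4H-pyran-2-carbaldehyde F15, and Pinnick oxidation (NaClO2, NaH2PO4, 2-methyl-2-butene, t-BuOH/H2O) gives 5.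

## Further compounds

F1 | step 7 | methyl 4-methoxy-3-(4,4,5,5-tetramethyl-1,3,2-dioxaborolan-2-yl)benzoate | COC(=O)c1ccc(OC)c(B2OC(C)(C)C(C)(C)O2)c1
F2 | step 7 | apigenin (5,7-dihydroxy-2-(4-hydroxyphenyl)-4H-chromen-4-one) | O=c1cc(-c2ccc(O)cc2)oc2cc(O)cc(O)c12
F3 | step 7 | 7-(benzyloxy)-2-[4-(benzyloxy)phenyl]-5-hydroxy-4H-chromen-4-one | O=c1cc(-c2ccc(OCc3ccccc3)cc2)oc2cc(OCc3ccccc3)cc(O)c12
F4 | step 7 | 7-(benzyloxy)-2-[4-(benzyloxy)phenyl]-5-hydroxy-6-iodo-4H-chromen-4-one | O=c1cc(-c2ccc(OCc3ccccc3)cc2)oc2cc(OCc3ccccc3)c(I)c(O)c12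
F5 | step 7 | methyl 3-{7-(benzyloxy)-2-[4-(benzyloxy)phenyl]-5-hydroxy-4-oxo-4H-chromen-6-yl}-4-methoxybenzoate | COC(=O)c1ccc(OC)c(-c2c(OCc3ccccc3)cc3oc(-c4ccc(OCc5ccccc5)cc4)cc(=O)c3c2O)c1
F6 | step 6 | 3-ethynyl-4-methoxybenzoic acid | OC(=O)c1ccc(OC)c(C#C)c1
F7 | step 6 | triisopropylsilyl 4-methoxy-3-{[(triisopropylsilyl)oxy]ethynyl}benzoate | CC(C)[Si](OC(=O)c1ccc(OC)c(C#CO[Si](C(C)C)(C(C)C)C(C)C)c1)(C(C)C)C(C)C
F8 | step 6 | triisopropylsilyl 3-[5-hydroxy-4-oxo-7-[(triisopropylsilyl)oxy]-2-{4-[(triisopropylsilyl)oxy]phenyl}-4H-chromen-6-yl]-4-methoxybenzoate | CC(C)[Si](OC(=O)c1ccc(OC)c(-c2c(O[Si](C(C)C)(C(C)C)C(C)C)cc3oc(-c4ccc(O[Si](C(C)C)(C(C)C)C(C)C)cc4)cc(=O)c3c2O)c1)(C(C)C)C(C)C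
F9 | step 6 | 3-[5,7-dihydroxy-2-(4-hydroxyphenyl)-4-oxo-4H-chromen-6-yl]-4-methoxybenzoic acid | OC(=O)c1ccc(OC)c(-c2c(O)cc3oc(-c4ccc(O)cc4)cc(=O)c3c2O)c1
F10 | step 4 | 6,6-dimethoxy-1-{4-[(triisopropylsilyl)oxy]phenyl}heptane-1,3,5-trione | CC(OC)(OC)C(=O)CC(=O)CC(=O)c1ccc(O[Si](C(C)C)(C(C)C)C(C)C)cc1
F11 | step 4 | 2-acetyl-6-{4-[(triisopropylsilyl)oxy]phenyl}-4H-pyran-4-one | CC(=O)c1cc(=O)cc(-c2ccc(O[Si](C(C)C)(C(C)C)C(C)C)cc2)o1
F12 | step 4 | 4,4,4-trifluoro-1-(4-oxo-6-{4-[(triisopropylsilyl)oxy]phenyl}-4H-pyran-2-yl)butane-1,3-dione | O=C(CC(=O)C(F)(F)F)c1cc(=O)cc(-c2ccc(O[Si](C(C)C)(C(C)C)C(C)C)cc2)o1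
F13 | step 3 | 1-{4-[(triisopropylsilyl)oxy]phenyl}hexane-1,3,5-trione | CC(=O)CC(=O)CC(=O)c1ccc(O[Si](C(C)C)(C(C)C)C(C)C)cc1
F14 | step 3 | 2-methyl-6-{4-[(triisopropylsilyl)oxy]phenyl}-4H-pyran-4-one | Cc1cc(=O)cc(-c2ccc(O[Si](C(C)C)(C(C)C)C(C)C)cc2)o1
F15 | step 3 | 4-oxo-6-{4-[(triisopropylsilyl)oxy]phenyl}-4H-pyran-2-carbaldehyde | O=Cc1cc(=O)cc(-c2ccc(O[Si](C(C)C)(C(C)C)C(C)C)cc2)o1
A1 | alternative 1 | apigenin | O=c1cc(-c2ccc(O)cc2)oc2cc(O)cc(O)c12
A2 | alternative 1 | 7-(benzyloxy)-2-[4-(benzyloxy)phenyl]-5-hydroxy-4H-chromen-4-one | O=c1cc(-c2ccc(OCc3ccccc3)cc2)oc2cc(OCc3ccccc3)cc(O)c12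
A3 | alternative 1 | 7-(benzyloxy)-2-[4-(benzyloxy)phenyl]-5-hydroxy-6-iodo-4H-chromen-4-one | O=c1cc(-c2ccc(OCc3ccccc3)cc2)oc2cc(OCc3ccccc3)c(I)c(O)c12
A4 | alternative 1 | [2-methoxy-5-(methoxycarbonyl)phenyl]boronic acid | COC(=O)c1ccc(OC)c(B(O)O)c1
A5 | alternative 1 | methyl 3-{7-(benzyloxy)-2-[4-(benzyloxy)phenyl]-5-hydroxy-4-oxo-4H-chromen-6-yl}-4-methoxybenzoate | COC(=O)c1ccc(OC)c(-c2c(OCc3ccccc3)cc3oc(-c4ccc(OCc5ccccc5)cc4)cc(=O)c3c2O)c1
A6 | alternative 2 | 7-(benzyloxy)-2-[4-(benzyloxy)phenyl]-6-(2,2-dimethoxyethenyl)-5-hydroxy-4H-chromen-4-one | COC(OC)=Cc1c(OCc2ccccc2)cc2oc(-c3ccc(OCc4ccccc4)cc3)cc(=O)c2c1O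
A7 | alternative 2 | methyl coumalate (methyl 2-oxo-2H-pyran-5-carboxylate) | COC(=O)c1ccc(=O)oc1
A8 | alternative 3 | [2-methoxy-5-(methoxycarbonyl)phenyl]lead triacetate | COC(=O)c1ccc(OC)c([Pb](OC(C)=O)(OC(C)=O)OC(C)=O)c1
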